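**Retrosynthetic overview**
- Ring letters: daidzein half = A (benzo ring), C (pyranone), B (4-hydroxyphenyl); genistein half = D (phenol ring at the biaryl bond), E (pyranone), F (phloroglucinol-derived ring).
- Key disconnection: both pyranones (rings C and E) are opened at O1–C2 (C–O) and C2–C3, giving a biaryl-linked bis(2-hydroxydeoxybenzoin) plus two one-carbon units; the two C–O ring closures are the last bond-forming event.
- The ring-A ketone is disconnected by Friedel–Crafts acylation with 4-hydroxyphenylacetic acid, and the ring-F ketone by acylation of phloroglucinol with a biaryl acetic acid; three methyl ethers are removed in between.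
- The A–D biaryl bond is disconnected by Suzuki coupling of 2,6-dimethoxyphenylboronic acid with 3-bromo-4-methoxyphenylacetic acid (the only biaryl C–C step, done first on simple pieces).
- Order of ring formation: rings A, B, D and F are bought as arenes; rings C and E are formed together in the final flask.

Assumption: the target SMILES has no stereodescriptor and no stereocentre, and the A–D biaryl axis (ortho groups OH, ring O and OH) is taken as freely rotating, so no stereocontrol is needed.

**Route**

Step 1
Reactants: 1 2,6-dimethoxyphenylboronic acid (1.6 equiv); 2 2-(3-bromo-4-methoxyphenyl)acetic acid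
Product: 3 2-[3-(2,6-dimethoxyphenyl)-4-methoxyphenyl]acetic acid
Conditions: Pd(OAc)2 (2 mol%), SPhos (4 mol%), K3PO4 (4 equiv), 1,4-dioxane/H2O 4:1, 90 °C, 12 h; then 1 M HCl
Reagents that add atoms: none
Why: Suzuki–Miyaura coupling, for which Pd(OAc)2/SPhos is well suited to tri-ortho-substituted biaryls and 2,6-dialkoxyarylboronic acids (excess 1 offsets protodeboronation), with the carboxylate as a spectator in aqueous base and no stereocentre formed.

Step 2
Reactants: 3 2-[3-(2,6-dimethoxyphenyl)-4-methoxyphenyl]acetic acid; 4 phloroglucinol (2 equiv)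
Product: 5 2-[3-(2,6-dimethoxyphenyl)-4-methoxyphenyl]-1-(2,4,6-trihydroxyphenyl)ethan-1-one
Conditions: BF3·OEt2 (neat), 80 °C, 2 h; then 10% aq. NaOAc
Reagents that add atoms: none
Why: BF3-mediated Friedel–Crafts C-acylation (Houben–Hoesch-type deoxybenzoin synthesis), a condensation with loss of water in which the acid is activated on boron, symmetric phloroglucinol gives a single regioisomer, the BF2 chelate of the product blocks a second acylation, and the much less nucleophilic methoxyarene rings and the methyl ethers are untouched.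

Step 3
Reactants: 5 2-[3-(2,6-dimethoxyphenyl)-4-methoxyphenyl]-1-(2,4,6-trihydroxyphenyl)ethan-1-one
Product: 6 2-[3-(2,6-dihydroxyphenyl)-4-hydroxyphenyl]-1-(2,4,6-trihydroxyphenyl)ethan-1-one
Conditions: BBr3 (10 equiv), CH2Cl2, −78 °C to 20 °C, 16 h; then ice/H2O (no methanol quench)
Reagents that add atoms: none
Why: Lewis-acid ether cleavage (BBr3 O-demethylation), in which each ArOMe is converted to ArOBBr2 and MeBr while the free phenols and the ketone only consume extra reagent, and cold water releases the hexaol without etherifying the phloroglucinol ring.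

Step 4
Reactants: 6 2-[3-(2,6-dihydroxyphenyl)-4-hydroxyphenyl]-1-(2,4,6-trihydroxyphenyl)ethan-1-one; 7 2-(4-hydroxyphenyl)acetic acid (2 equiv)
Product: 10 7-hydroxy-8-[2-hydroxy-5-(5,7-dihydroxy-4-oxo-4H-chromen-3-yl)phenyl]-3-(4-hydroxyphenyl)-4H-chromen-4-one, via bis-deoxybenzoin 8 (not isolated), via bis-enaminone 9 (not isolated)
Conditions: BF3·OEt2 (neat), 75 °C, 3 h; then Me2NCH(OMe)2 (10 equiv) in 1,4-dioxane, 0 to 60 °C, 3 h; then 10% aq. NaOAc, 70 °C, 1 h
Reagents that add atoms: N,N-dimethylformamide dimethyl acetal, COC(OC)N(C)C (supplies the two C2 methine carbons)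
Why: Proposed new method: after an ordinary BF3-mediated Friedel–Crafts acylation of ring A at its only activated position (ortho to one OH, para to the other) gives 8 with loss of water, a twofold boron-difluoride-templated (5+1) methine annulation is run in the same flask, in which BF3 strips methoxide from the amide acetal to give the methoxymethylene-dimethyliminium ion, the BF2-chelated enols of both 2-hydroxydeoxybenzoin units attack it at the benzylic carbon (chelation masks the ortho hydroxyls and carbonyls and acidifies the CH2), loss of MeOH gives bis-enaminone 9, and on warm aqueous NaOAc each freed ortho-OH adds to its enaminone carbon and expels Me2NH (addition–elimination), forming both O1–C2 bonds and rings C and E at once; the closest known reaction types are the BF3·OEt2/DMF/MsCl Vilsmeier-type one-pot annulation of single 2-hydroxydeoxybenzoins and the thermal amide-acetal enaminone cyclisation, whereas a sulfonyl-chloride-free, BF3-activated amide-acetal version run twofold on a biaryl-linked bis-deoxybenzoin with seven free hydroxyls is not described.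

**Compound list**
1 | 2,6-dimethoxyphenylboronic acid | COc1cccc(OC)c1B(O)O | starting material
2 | 2-(3-bromo-4-methoxyphenyl)acetic acid | COc1ccc(CC(=O)O)cc1Br | starting material
3 | 2-[3-(2,6-dimethoxyphenyl)-4-methoxyphenyl]acetic acid | COc1ccc(CC(=O)O)cc1-c1c(OC)cccc1OC | intermediate
4 | phloroglucinol (benzene-1,3,5-triol) | Oc1cc(O)cc(O)c1 | starting material
5 | 2-[3-(2,6-dimethoxyphenyl)-4-methoxyphenyl]-1-(2,4,6-trihydroxyphenyl)ethan-1-one | COc1ccc(CC(=O)c2c(O)cc(O)cc2O)cc1-c1c(OC)cccc1OC | intermediate
6 | 2-[3-(2,6-dihydroxyphenyl)-4-hydroxyphenyl]-1-(2,4,6-trihydroxyphenyl)ethan-1-one | Oc1ccc(CC(=O)c2c(O)cc(O)cc2O)cc1-c1c(O)cccc1O | intermediate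
7 | 2-(4-hydroxyphenyl)acetic acid | OC(=O)Cc1ccc(O)cc1 | starting material
8 | 1-{2,4-dihydroxy-3-[2-hydroxy-5-(2-oxo-2-(2,4,6-trihydroxyphenyl)ethyl)phenyl]phenyl}-2-(4-hydroxyphenyl)ethan-1-one (bis-deoxybenzoin, held as BF2 chelates) | O=C(Cc1ccc(O)cc1)c1ccc(O)c(-c2cc(CC(=O)c3c(O)cc(O)cc3O)ccc2O)c1O | intermediate
9 | 3-(dimethylamino)-1-{3-[5-(1-(dimethylamino)-3-oxo-3-(2,4,6-trihydroxyphenyl)prop-1-en-2-yl)-2-hydroxyphenyl]-2,4-dihydroxyphenyl}-2-(4-hydroxyphenyl)prop-2-en-1-one (bis-enaminone, C=C geometry undefined and irrelevant, held as BF2 chelates) | CN(C)C=C(C(=O)c1ccc(O)c(-c2cc(C(=CN(C)C)C(=O)c3c(O)cc(O)cc3O)ccc2O)c1O)c1ccc(O)cc1 | intermediate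
10 | 7-hydroxy-8-[2-hydroxy-5-(5,7-dihydroxy-4-oxo-4H-chromen-3-yl)phenyl]-3-(4-hydroxyphenyl)-4H-chromen-4-one (CNP0484003.0) | O=c1c(-c2ccc(O)cc2)coc2c(-c3cc(-c4coc5cc(O)cc(O)c5c4=O)ccc3O)c(O)ccc12 | target

**Step count and risks**

Total steps: 4. Longest linear sequence: 4 (1/2 → 3 → 5 → 6 → 10).

Three steps most likely to fail:

Step 4 (proposed new method). The amide acetal may be consumed by the water and excess acid left from the acylation. One enaminone may form faster than the other, giving mono-cyclised material. The hot BF3 stage could also dehydrate the 2,2',6-trihydroxybiphenyl unit to a dibenzofuran. The fallback uses only known chemistry; it sets out from 5 and comes back at 10, building the two pyranones one after the other. Ring E is closed on 5 with the established BF3·OEt2/DMF/MsCl annulation (55 °C) to give 5,7-dihydroxy-3-[3-(2,6-dimethoxyphenyl)-4-methoxyphenyl]-4H-chromen-4-one F1. BBr3 in CH2Cl2 then removes the three methyl groups to give 3-[3-(2,6-dihydroxyphenyl)-4-hydroxyphenyl]-5,7-dihydroxy-4H-chromen-4-one F2. Finally the established one-pot sequence is run on ring A: 7 in BF3·OEt2 at 75 °C gives 1-{2,4-dihydroxy-3-[2-hydroxy-5-(5,7-dihydroxy-4-oxo-4H-chromen-3-yl)phenyl]phenyl}-2-(4-hydroxyphenyl)ethan-1-one F3, which is not isolated and is closed with DMF/MsCl in the same flask to 10.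

Step 1. 2,6-Dimethoxyphenylboronic acid protodeboronates readily under aqueous base, and the biaryl is tri-ortho-substituted. The fallback sets out from 2 and comes back at 3, inverting the polarity of the coupling so that boron sits on the less hindered ring. Miyaura borylation of 2 (bis(pinacolato)diboron, PdCl2(dppf), KOAc, 1,4-dioxane, 90 °C) gives 2-[4-methoxy-3-(4,4,5,5-tetramethyl-1,3,2-dioxaborolan-2-yl)phenyl]acetic acid F4. This is coupled with commercial 2-bromo-1,3-dimethoxybenzene (COc1cccc(OC)c1Br; Pd(OAc)2, SPhos, K3PO4, dioxane/H2O) to give 3.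

Step 3. Demethylation of the polyphenolic ketone 5 may stall at the hindered 2,6-dimethoxy ring or suffer from insoluble boron complexes. The fallback sets out from 3 and comes back at 6, moving the deprotection ahead of the ketone synthesis. BBr3 (CH2Cl2, −78 to 20 °C) on the simple acid 3 gives 2-[3-(2,6-dihydroxyphenyl)-4-hydroxyphenyl]acetic acid F5. F5 then acylates phloroglucinol 4 (3 equiv, BF3·OEt2, 60 °C; excess 4 and the lower temperature favour phloroglucinol over the free resorcinol ring of F5) to give 6.

Further compounds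
F1 | step 4 | 5,7-dihydroxy-3-[3-(2,6-dimethoxyphenyl)-4-methoxyphenyl]-4H-chromen-4-one | COc1ccc(-c2coc3cc(O)cc(O)c3c2=O)cc1-c1c(OC)cccc1OC
F2 | step 4 | 3-[3-(2,6-dihydroxyphenyl)-4-hydroxyphenyl]-5,7-dihydroxy-4H-chromen-4-one | Oc1ccc(-c2coc3cc(O)cc(O)c3c2=O)cc1-c1c(O)cccc1O
F3 | step 4 | 1-{2,4-dihydroxy-3-[2-hydroxy-5-(5,7-dihydroxy-4-oxo-4H-chromen-3-yl)phenyl]phenyl}-2-(4-hydroxyphenyl)ethan-1-one | O=C(Cc1ccc(O)cc1)c1ccc(O)c(-c2cc(-c3coc4cc(O)cc(O)c4c3=O)ccc2O)c1O
F4 | step 1 | 2-[4-methoxy-3-(4,4,5,5-tetramethyl-1,3,2-dioxaborolan-2-yl)phenyl]acetic acid | COc1ccc(CC(=O)O)cc1B1OC(C)(C)C(C)(C)O1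
F5 | step 3 | 2-[3-(2,6-dihydroxyphenyl)-4-hydroxyphenyl]acetic acid | OC(=O)Cc1ccc(O)c(-c2c(O)cccc2O)c1
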